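**Retrosynthetic overview**

- The strategy rests on the Ar–C1H2–C2H2–C3(=O) end of the heptane chain: the C3 carbonyl is β to the benzylic carbon C1, so this end is a ketone homoenolate bonded to a guaiacyl ring. The C1–aryl bond is therefore cut to give a 1-(4-arylbutyl)cyclopropan-1-ol and 4-bromoguaiacol, both phenols carried as MOM ethers.
- The cyclopropanol comes from ethyl 5-arylpentanoate by a Kulinkovich reaction: C3 is the former ester carbon, and C1 and C2 are the two ring CH2 groups supplied by EtMgBr.
- The ester comes from MOM-protected vanillin, which supplies C7 and one arene; a vinylogous Horner–Wadsworth–Emmons olefination adds C3–C6, followed by hydrogenation.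
- Ring order: both benzene rings are bought intact. The only ring made is the cyclopropane (step 4), and it is opened again in step 6; the last step frees both phenols.

Key step: step 6

Remark: the target has no stereocentre and no stereogenic alkene. Chain carbons are numbered C1 to C7 from the benzylic carbon nearer the carbonyl, so the ketone is C3.

Step 1
Reactants: 1 vanillin (4-hydroxy-3-methoxybenzaldehyde)
Product: 2 3-methoxy-4-(methoxymethoxy)benzaldehyde
Conditions: MOMCl, K2CO3, acetone, 0 °C to rt
Reagents that add atoms: chloromethyl methyl ether (MOMCl), COCCl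
Why: O-alkylation of the potassium phenoxide by the reactive α-chloro ether (phenol protection as a methoxymethyl acetal) should mask the acidic OH before the basic and organometallic steps that follow, the aldehyde being untouched.

Step 2
Reactants: 2 3-methoxy-4-(methoxymethoxy)benzaldehyde; 3 triethyl 4-phosphonocrotonate [ethyl (2E)-4-(diethoxyphosphoryl)but-2-enoate]
Product: 4 ethyl (2E,4E)-5-[3-methoxy-4-(methoxymethoxy)phenyl]penta-2,4-dienoate
Conditions: LiN(SiMe3)2, THF, −78 °C to rt
Reagents that add atoms: none
Why: In this vinylogous Horner–Wadsworth–Emmons olefination the delocalised phosphonate anion should attack the non-enolisable aryl aldehyde through the carbon next to phosphorus and eliminate diethyl phosphate to give the conjugated dienoate, whose alkene geometry is irrelevant because both double bonds are saturated in the next step.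

Step 3
Reactants: 4 ethyl (2E,4E)-5-[3-methoxy-4-(methoxymethoxy)phenyl]penta-2,4-dienoate
Product: 5 ethyl 5-[3-methoxy-4-(methoxymethoxy)phenyl]pentanoate
Conditions: H2 (1 atm), Pd/C (10 wt % palladium on carbon), EtOAc, rt
Reagents that add atoms: none
Why: Heterogeneous catalytic hydrogenation should saturate both conjugated alkenes, while the ester, the arene and the MOM acetal (no benzylic C–O bond is present) are stable under these neutral conditions.

Step 4
Reactants: 5 ethyl 5-[3-methoxy-4-(methoxymethoxy)phenyl]pentanoate
Product: 6 1-{4-[3-methoxy-4-(methoxymethoxy)phenyl]butyl}cyclopropan-1-ol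
Conditions: EtMgBr (3 equiv, slow addition), Ti(OiPr)4 (20 mol %), THF, 0 °C to rt; then sat. aq NH4Cl
Reagents that add atoms: ethylmagnesium bromide (EtMgBr), CC[Mg]Br
Why: In the Kulinkovich cyclopropanation, EtMgBr and Ti(OiPr)4 form the titanacyclopropane (iPrO)2Ti(C2H4), a 1,2-dicarbanion equivalent that should add twice to the ester carbon with loss of ethoxide to give the 1-substituted cyclopropanol, the aryl ethers and the MOM acetal being inert.

Step 5
Reactants: 7 4-bromo-2-methoxyphenol
Product: 8 4-bromo-2-methoxy-1-(methoxymethoxy)benzene
Conditions: MOMCl, K2CO3, acetone, 0 °C to rt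
Reagents that add atoms: chloromethyl methyl ether (MOMCl), COCCl
Why: The same phenoxide O-alkylation (MOM protection) should prevent a phenoxide from forming under the carbonate base of the coupling, which would make the aryl bromide too electron-rich for oxidative addition.

Step 6
Reactants: 6 1-{4-[3-methoxy-4-(methoxymethoxy)phenyl]butyl}cyclopropan-1-ol; 8 4-bromo-2-methoxy-1-(methoxymethoxy)benzene
Product: 9 1,7-bis[3-methoxy-4-(methoxymethoxy)phenyl]heptan-3-one
Conditions: Pd(OAc)2 (5 mol %), XPhos (2-dicyclohexylphosphino-2',4',6'-triisopropylbiphenyl, 10 mol %), Cs2CO3 (2 equiv), toluene, 80 °C, argon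
Reagents that add atoms: none
Why: Zerovalent palladium, formed in the flask from Pd(OAc)2 and the phosphine, should insert into the C–Br bond of 8, and carbonate-assisted exchange of bromide for the alkoxide of 6 gives the divalent arylpalladium cyclopropanolate ArPd(L)OC(R)(CH2)2. Strain-driven β-carbon elimination then cleaves one ring C–C bond to the palladium homoenolate ArPd(L)CH2CH2C(=O)R, in which the former carbinol carbon is already the C3 ketone, and reductive elimination forms the C1–aryl bond and returns zerovalent palladium. The closest known reaction type is the palladium-catalysed ring-opening cross-coupling of 1-substituted cyclopropanols, acting as ketone homoenolate equivalents, with aryl bromides. No ring is closed and no stereocentre is created; the cyclopropane made in step 4 is consumed. The step needs reductive elimination to outpace β-hydride elimination to the vinyl ketone, which the bulky, electron-rich biaryl phosphine should favour by accelerating C–C bond formation at palladium. Site selectivity in ring cleavage is not an issue because the two ring CH2 groups of 6 are equivalent, and the MOM acetals and methyl ethers are inert to Cs2CO3 in toluene.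

Step 7
Reactants: 9 1,7-bis[3-methoxy-4-(methoxymethoxy)phenyl]heptan-3-one
Product: 10 1,7-bis(4-hydroxy-3-methoxyphenyl)heptan-3-one
Conditions: HCl (2 M aq, 10 vol %), MeOH, 50 °C; then H2O, aq NaHCO3
Reagents that add atoms: none
Why: Acid-catalysed acetal exchange with methanol should cleave both aryl MOM ethers and trap the formaldehyde unit as dimethoxymethane, away from the electron-rich rings, while the water present keeps the C3 ketone free of ketal.

**Compound list**

1 | vanillin (4-hydroxy-3-methoxybenzaldehyde) | COc1cc(C=O)ccc1O | starting material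
2 | 3-methoxy-4-(methoxymethoxy)benzaldehyde | COCOc1ccc(C=O)cc1OC | intermediate
3 | triethyl 4-phosphonocrotonate [ethyl (2E)-4-(diethoxyphosphoryl)but-2-enoate] | CCOC(=O)/C=C/CP(=O)(OCC)OCC | starting material
4 | ethyl (2E,4E)-5-[3-methoxy-4-(methoxymethoxy)phenyl]penta-2,4-dienoate | CCOC(=O)/C=C/C=C/c1ccc(OCOC)c(OC)c1 | intermediate
5 | ethyl 5-[3-methoxy-4-(methoxymethoxy)phenyl]pentanoate | CCOC(=O)CCCCc1ccc(OCOC)c(OC)c1 | intermediate
6 | 1-{4-[3-methoxy-4-(methoxymethoxy)phenyl]butyl}cyclopropan-1-ol | OC1(CCCCc2ccc(OCOC)c(OC)c2)CC1 | intermediate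
7 | 4-bromo-2-methoxyphenol | COc1cc(Br)ccc1O | starting material
8 | 4-bromo-2-methoxy-1-(methoxymethoxy)benzene | COCOc1ccc(Br)cc1OC | intermediate
9 | 1,7-bis[3-methoxy-4-(methoxymethoxy)phenyl]heptan-3-one | COCOc1ccc(CCCCC(=O)CCc2ccc(OCOC)c(OC)c2)cc1OC | intermediate
10 | 1,7-bis(4-hydroxy-3-methoxyphenyl)heptan-3-one | COc1cc(CCCCC(=O)CCc2ccc(O)c(OC)c2)ccc1O | target

**Step count**

Total step count: 7 (steps 1–4 build cyclopropanol 6, step 5 prepares bromide 8, steps 6 and 7 join the two and deprotect).
Longest linear sequence: 6 steps (steps 1, 2, 3, 4, 6, 7; from vanillin 1 to target 10).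

**Steps most likely to fail, with fallbacks**

1. Step 6. β-Hydride elimination from the palladium homoenolate, or its protonation, may outrun reductive elimination, so that the cyclopropanol is consumed without forming the C1–aryl bond. The fallback sets out from 6 and 8 and returns at 9, and makes β-hydride elimination the intended pathway. Cyclopropanol 6 is opened oxidatively (Pd(OAc)2 cat., pyridine, O2 1 atm, toluene, 80 °C) to the vinyl ketone 7-[3-methoxy-4-(methoxymethoxy)phenyl]hept-1-en-3-one F1. Heck arylation of F1 with bromide 8 under ligand-free phase-transfer conditions (Pd(OAc)2, Bu4NCl, NaHCO3, DMF, 80 °C) should give the enone (E)-1,7-bis[3-methoxy-4-(methoxymethoxy)phenyl]hept-1-en-3-one F2. Hydrogenation of its C1=C2 bond (H2, Pd/C, EtOAc, rt, stopped after one equivalent to spare the ketone) should then deliver 9.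

2. Step 4. Ligand exchange at titanium may be slow relative to direct attack of EtMgBr on the ester, leading to over-alkylation of the carbonyl or to stalled turnover. The fallback sets out from 5 and returns at 6, building the cyclopropanol by cyclopropanation of an enol silane instead.
   - Ester 5 is converted (MeNH(OMe)·HCl, iPrMgCl, THF, −20 °C) into the Weinreb amide N-methoxy-N-methyl-5-[3-methoxy-4-(methoxymethoxy)phenyl]pentanamide F3.
   - MeMgBr (THF, 0 °C) should give the methyl ketone 6-[3-methoxy-4-(methoxymethoxy)phenyl]hexan-2-one F4.
   - Kinetic enolisation on the methyl side (LiN(iPr)2, Me3SiCl, THF, −78 °C) should give the enol silane trimethyl({6-[3-methoxy-4-(methoxymethoxy)phenyl]hex-1-en-2-yl}oxy)silane F5.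
   - Simmons–Smith cyclopropanation in the Furukawa variant (Et2Zn, CH2I2, CH2Cl2, 0 °C) should give the siloxycyclopropane (1-{4-[3-methoxy-4-(methoxymethoxy)phenyl]butyl}cyclopropoxy)trimethylsilane F6.
   - Mild methanolysis (K2CO3, MeOH, rt) then frees cyclopropanol 6.

3. Step 2. The delocalised, weakly nucleophilic phosphonate anion may add sluggishly to the electron-rich aldehyde, or may self-condense, so that olefination stays incomplete. The fallback sets out from 2 and returns at 5. A Wittig reaction of 2 with the non-stabilised ylide from (3-ethoxycarbonylpropyl)triphenylphosphonium bromide (NaN(SiMe3)2, THF, −78 °C to rt) should give ethyl (4Z)-5-[3-methoxy-4-(methoxymethoxy)phenyl]pent-4-enoate F7 as the major isomer; its geometry is of no consequence. Hydrogenation under the conditions of step 3 (H2, Pd/C, EtOAc, rt) then gives ester 5 directly.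

**Further compounds**

F1 | step 6 | 7-[3-methoxy-4-(methoxymethoxy)phenyl]hept-1-en-3-one | C=CC(=O)CCCCc1ccc(OCOC)c(OC)c1
F2 | step 6 | (E)-1,7-bis[3-methoxy-4-(methoxymethoxy)phenyl]hept-1-en-3-one | COCOc1ccc(/C=C/C(=O)CCCCc2ccc(OCOC)c(OC)c2)cc1OC
F3 | step 4 | N-methoxy-N-methyl-5-[3-methoxy-4-(methoxymethoxy)phenyl]pentanamide | CON(C)C(=O)CCCCc1ccc(OCOC)c(OC)c1
F4 | step 4 | 6-[3-methoxy-4-(methoxymethoxy)phenyl]hexan-2-one | CC(=O)CCCCc1ccc(OCOC)c(OC)c1
F5 | step 4 | trimethyl({6-[3-methoxy-4-(methoxymethoxy)phenyl]hex-1-en-2-yl}oxy)silane | C=C(O[Si](C)(C)C)CCCCc1ccc(OCOC)c(OC)c1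
F6 | step 4 | (1-{4-[3-methoxy-4-(methoxymethoxy)phenyl]butyl}cyclopropoxy)trimethylsilane | C[Si](C)(C)OC1(CCCCc2ccc(OCOC)c(OC)c2)CC1
F7 | step 2 | ethyl (4Z)-5-[3-methoxy-4-(methoxymethoxy)phenyl]pent-4-enoate | CCOC(=O)CC/C=C\c1ccc(OCOC)c(OC)c1
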